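The flasks are read at 6.0 h, so the meeting began by asking what each one holds at that hour.

| flask | substrate | partner | temperature | time |
|---|---|---|---|---|
| grey | 20 mM | 26.0 mM | 45 °C | 6.0 h |
| amber | 20 mM | 26.0 mM | 65 °C | 6.0 h |
| teal | 20 mM | 26.0 mM | 25 °C | 6.0 h |

- the best flask by amount of target, in percent of the substrate charged; "all alike" if 1.5 percentage points covers them all (grey / amber / teal / all alike)
- amount of target at the end, in percent of the substrate charged, grey
- amount of target at the end, in percent of the substrate charged, amber
- amount of target at the end, in percent of the substrate charged, teal

- a species is counted by the substrate in it: one side product counts as two
- two of one species on the left: rate k times its square, two consumed each time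
- at 25 °C the constants are as listed, elsewhere as the activation energies make them

    substrate + partner → target (k1 = 0.15 L mol⁻¹ min⁻¹, Ea1 = 49.0 kJ mol⁻¹)
    2 substrate → side product (k2 = 0.069 L mol⁻¹ min⁻¹, Ea2 = 70.0 kJ mol⁻¹)
    (constants at 25 °C)

I argued that one number carries most of the answer. Substrate is the limiting reagent, charged at less than partner, with 1.30 equivalents of partner, and each portion of it chooses between two routes, at odds that shift as it falls. I proposed replacing that falling curve by its mean: substrate left at half of its charge, partner counted as charged. The target step's constant times the equivalents then stands against the side step's constant alone. The ratio of the two constants, target over side, is 2.17 in teal, 1.28 in grey and 0.798 in amber. So amber's share comes to 50.9%, grey's to 62.4% and teal's to 73.9%. I named this the mean share, a selectivity averaged over the run: my estimate of the fraction of the charge that ends as target once the substrate is consumed.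

A colleague objected that a share counts only if the substrate is used up by the reading. I answered with a mean lifetime, taking partner at its charge less half of what target takes. Teal's lifetime came to 3.99 h by this estimate, so the run lasts 1.50 lifetimes and should leave a fraction 22.2% of substrate, and teal should read 57.4%. Grey's lifetime is 0.905 h and amber's 0.233 h, both far shorter than the run, so those two should read their shares. My order put grey above teal and teal above amber.

The forecast named grey, with 59.6% for grey, 52% for amber and 51.6% for teal, grey being “nearly finished with selectivity still decent”. My figures differed from the forecast's in each flask, and the widest gap was at teal, where mine stood higher; the forecast also put amber above teal.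

The simulation gives grey as best, with 59.6% for grey, 52.0% for amber and 51.6% for teal, as forecast. In amber the target route's use of substrate stood at 0.52 of the side route's at the start and 1.1 at 0.198 h, when half of the target route's turnover up to the reading was done; as a share at that moment that is 52.4%, beside the mean share 50.9%. Teal, with 22.3% of substrate left, had turned 66.4% of the used part into target, below its mean share 73.9%.

The neighbour, amber with 5.0 mM of substrate, has 5.20 equiv of partner, so the mean share gives 80.6%. The computed flask holds 80.8%.

The rate constants were set for the occasion; no experiment stands behind them.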